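The route rests on cutting C4a'–C5' and C8a'–C8' of the naphthazarin (unit B). Its outer ring C5'–C8' bears only para hydroxyls at C5' and C8' and hydrogens at C6' and C7', so it is the bis-enol of a succinoyl bridge across the CH=CH bond of a 2-aryl-3-methylbenzoquinone. One Diels–Alder reaction of 2,5-bis(trimethylsilyloxy)furan with that bond, followed by acid, closes this ring at the correct oxidation level and frees the C5 phenol in the same flask. The precursor is the bisquinone, carried as its C5 methoxymethyl ether, which comes from a Suzuki coupling, a semisquarate benzannulation and one (NH4)2Ce(NO3)6 oxidation.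

Key step: step 8

Remark: the target carries no descriptor for the C8–C2' biaryl axis, so the axis is formed without control (racemate expected); unprimed locants refer to the methoxynaphthoquinone (unit A), primed locants to unit B and to the atoms that become unit B; the arylboronic acid of step 2 is taken to be a catalogue compound.

Step 1
Reactants: 1 2-bromo-1,4-dimethoxybenzene
Product: 3 2-bromo-1,4-dimethoxy-3-methylbenzene, via (2-bromo-3,6-dimethoxyphenyl)lithium 2 (not isolated)
Conditions: LiN(iPr)2 (1.1 equiv), THF, −78 °C; then MeI, −78 °C to rt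
Reagents that add atoms: iodomethane, CI
Why: Directed ortho-metalation removes the most acidic ring hydrogen, the one flanked by bromine and methoxy, and the aryllithium is methylated at −78 °C before loss of LiBr to an aryne can set in.

Step 2
Reactants: 3 2-bromo-1,4-dimethoxy-3-methylbenzene; 4 (4-hydroxy-2-methylphenyl)boronic acid
Product: 5 3',6'-dimethoxy-2,2'-dimethylbiphenyl-4-ol
Conditions: Pd(OAc)2 (3 mol%), SPhos (dicyclohexyl(2',6'-dimethoxybiphenyl-2-yl)phosphine, 6 mol%), K3PO4 (3 equiv), toluene/H2O 10:1, 90 °C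
Reagents that add atoms: none
Why: Suzuki–Miyaura coupling, in which a bulky dialkylbiarylphosphine on zerovalent palladium is the standard answer to a hindered, electron-rich bromide and a tri-ortho-substituted biaryl, while the free phenol is tolerated as its phenoxide.

Step 3
Reactants: 5 3',6'-dimethoxy-2,2'-dimethylbiphenyl-4-ol
Product: 6 3,6-dimethoxy-4'-(methoxymethoxy)-2,2'-dimethylbiphenyl
Conditions: MOMCl, iPr2NEt, CH2Cl2, 0 °C to rt
Reagents that add atoms: chloromethyl methyl ether, COCCl
Why: Williamson-type O-alkylation of the phenol; the MOM acetal is chosen because it directs the metalation of step 5, survives heat and oxidation, and is cleaved by the acid that ends step 8.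

Step 4
Reactants: 7 dimethyl squarate (3,4-dimethoxycyclobut-3-ene-1,2-dione)
Product: 9 3-methoxycyclobut-3-ene-1,2-dione (methyl semisquarate), via 4-hydroxy-2,3-dimethoxycyclobut-2-en-1-one 8 (not isolated)
Conditions: LiAlH(OtBu)3, THF, −78 to 0 °C; then conc. HCl (cat.), CH2Cl2, rt
Reagents that add atoms: water, O
Why: Selective 1,2-reduction of one carbonyl by the bulky alkoxyaluminium hydride, then acid-catalysed allylic transposition (vinylogous ester hydrolysis) in which the ionised carbinol gives a methoxy-stabilised cyclobutenyl cation that takes up water at the distal methoxy carbon and expels methanol.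

Step 5
Reactants: 6 3,6-dimethoxy-4'-(methoxymethoxy)-2,2'-dimethylbiphenyl; 9 3-methoxycyclobut-3-ene-1,2-dione
Product: 11 4-[5-(3,6-dimethoxy-2-methylphenyl)-2-(methoxymethoxy)-4-methylphenyl]-4-hydroxy-3-methoxycyclobut-2-en-1-one (racemic carbinol), via aryllithium 10 (not isolated)
Conditions: n-BuLi (1.05 equiv), THF, 0 °C; then 9, THF, −78 °C; NH4Cl (aq)
Reagents that add atoms: none
Why: Directed ortho-metalation (the MOM acetal outranks the methoxy groups as director and its other ortho position is hindered by the methyl group) followed by 1,2-addition of the aryllithium to the more electrophilic carbonyl of 9, the one bonded to the methoxy-bearing carbon and not deactivated as a vinylogous ester; the racemic carbinol centre is destroyed in step 6.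

Step 6
Reactants: 11 4-[5-(3,6-dimethoxy-2-methylphenyl)-2-(methoxymethoxy)-4-methylphenyl]-4-hydroxy-3-methoxycyclobut-2-en-1-one
Product: 15 3-methoxy-5-(methoxymethoxy)-7-methyl-8-(2-methyl-3,6-dioxocyclohexa-1,4-dien-1-yl)naphthalene-1,4-dione, via dienylketene 12 (not isolated), via naphthalene-1,4-diol 13 (not isolated), via monoquinone 14 (not isolated)
Conditions: p-xylene, 138 °C; evaporate; then (NH4)2Ce(NO3)6 (5 equiv), MeCN/H2O, 0 °C
Reagents that add atoms: water, O
Why: Thermal ring expansion of a 4-aryl-4-hydroxycyclobutenone (4π electrocyclic opening with the hydroxyl turning outward to ketene 12, 6π electrocyclisation onto the only free ortho carbon, tautomerisation to hydroquinone 13), after which tetravalent cerium should oxidise the hydroquinone to 14 and oxidatively demethylate the para-dimethoxyarene, with oxygen from water, to the second quinone in the same flask.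

Step 7
Reactants: 16 succinic anhydride
Product: 17 2,5-bis(trimethylsilyloxy)furan
Conditions: Me3SiCl (2.4 equiv), Et3N, ZnCl2 (cat.), MeCN, rt to 50 °C; filtration under argon, distillation
Reagents that add atoms: chlorotrimethylsilane, C[Si](C)(C)Cl
Why: Double enol silylation of the anhydride (silyl ketene acetal formation under Lewis acid and amine), driven by the aromatic furan that results.

Step 8
Reactants: 15 3-methoxy-5-(methoxymethoxy)-7-methyl-8-(2-methyl-3,6-dioxocyclohexa-1,4-dien-1-yl)naphthalene-1,4-dione; 17 2,5-bis(trimethylsilyloxy)furan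
Product: 21 8'-hydroxy-3-methoxyisodiospyrin (target), via oxa-bridged cycloadduct 18 (not isolated), via tetraone tautomer 19 (not isolated), via MOM-protected target 20 (not isolated)
Conditions: 17 (2.5 equiv), CH2Cl2, −78 °C to rt; then HCl in MeOH (1.25 M), 40 °C
Reagents that add atoms: none
Why: Furan 17 should add through its carbons C2 and C5 to the CH=CH bond (C4a'=C8a') of the benzoquinone ring of 15 in a concerted, normal-electron-demand [4+2] cycloaddition to give the bridged bis(silyl ketal) 18, and acidic methanol then desilylates the bridgeheads, collapses the bridge to tetraone 19 and, after double enolisation to 20, removes the MOM acetal. The closest known reaction type is the Diels–Alder reaction of 2,5-bis(trimethylsilyloxy)furan with quinones and acetylenic esters, which delivers para-dihydroxyarenes once the oxygen bridge has opened. The one new ring, C4a'–C5'–C6'–C7'–C8'–C8a', is closed by intermolecular [4+2] annulation in which both ring bonds, C4a'–C5' and C8a'–C8', form suprafacially on diene and dienophile. Since 19 is the keto tautomer of the naphthazarin, no oxidant is needed and no ether on C5' or C8' has to be cleaved afterwards. The stereocentres of 18 (cis ring fusion and two bridgeheads) are transient, are left uncontrolled and vanish on aromatisation, so no stereocentre of the product depends on this step. Three quinone alkenes compete and the substrate sorts them: the fully substituted C2'=C3' bond is blocked, the C2=C3 bond of unit A is made electron-richer by its methoxy group, only C4a'=C8a' is a bare enedione alkene, and the MOM acetal removes the acidic, carbonyl-activating peri hydroxyl that would otherwise quench the silyl diene.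

Compound list
1 | 2-bromo-1,4-dimethoxybenzene | COc1ccc(OC)c(Br)c1 | starting material
2 | (2-bromo-3,6-dimethoxyphenyl)lithium | [Li]c1c(OC)ccc(OC)c1Br | intermediate
3 | 2-bromo-1,4-dimethoxy-3-methylbenzene | COc1ccc(OC)c(Br)c1C | intermediate
4 | (4-hydroxy-2-methylphenyl)boronic acid | Cc1cc(O)ccc1B(O)O | starting material
5 | 3',6'-dimethoxy-2,2'-dimethylbiphenyl-4-ol | Cc1cc(O)ccc1-c1c(C)c(OC)ccc1OC | intermediate
6 | 3,6-dimethoxy-4'-(methoxymethoxy)-2,2'-dimethylbiphenyl | COCOc1ccc(-c2c(C)c(OC)ccc2OC)c(C)c1 | intermediate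
7 | dimethyl squarate (3,4-dimethoxycyclobut-3-ene-1,2-dione) | COC1=C(OC)C(=O)C1=O | starting material
8 | 4-hydroxy-2,3-dimethoxycyclobut-2-en-1-one (racemic) | COC1=C(OC)C(O)C1=O | intermediate
9 | 3-methoxycyclobut-3-ene-1,2-dione | COC1=CC(=O)C1=O | intermediate
10 | [5-(3,6-dimethoxy-2-methylphenyl)-2-(methoxymethoxy)-4-methylphenyl]lithium | [Li]c1cc(-c2c(C)c(OC)ccc2OC)c(C)cc1OCOC | intermediate
11 | 4-[5-(3,6-dimethoxy-2-methylphenyl)-2-(methoxymethoxy)-4-methylphenyl]-4-hydroxy-3-methoxycyclobut-2-en-1-one (racemic) | COC1=CC(=O)C1(O)c1cc(-c2c(C)c(OC)ccc2OC)c(C)cc1OCOC | intermediate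
12 | dienylketene from ring opening of 11: 4-aryl-4-hydroxy-3-methoxybuta-1,3-dien-1-one | COC(C=C=O)=C(O)c1cc(-c2c(C)c(OC)ccc2OC)c(C)cc1OCOC | intermediate
13 | 8-(3,6-dimethoxy-2-methylphenyl)-3-methoxy-5-(methoxymethoxy)-7-methylnaphthalene-1,4-diol | COc1cc(O)c2c(-c3c(C)c(OC)ccc3OC)c(C)cc(OCOC)c2c1O | intermediate
14 | 8-(3,6-dimethoxy-2-methylphenyl)-3-methoxy-5-(methoxymethoxy)-7-methylnaphthalene-1,4-dione | COC1=CC(=O)c2c(-c3c(C)c(OC)ccc3OC)c(C)cc(OCOC)c2C1=O | intermediate
15 | 3-methoxy-5-(methoxymethoxy)-7-methyl-8-(2-methyl-3,6-dioxocyclohexa-1,4-dien-1-yl)naphthalene-1,4-dione (bisquinone precursor as C5 MOM ether) | COC1=CC(=O)c2c(C3=C(C)C(=O)C=CC3=O)c(C)cc(OCOC)c2C1=O | intermediate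
16 | succinic anhydride | O=C1CCC(=O)O1 | starting material
17 | 2,5-bis(trimethylsilyloxy)furan | C[Si](C)(C)Oc1ccc(O[Si](C)(C)C)o1 | intermediate
18 | 2-(unit A)-3-methyl-5,8-bis(trimethylsilyloxy)-4a,5,8,8a-tetrahydro-5,8-epoxynaphthalene-1,4-dione, cis-fused, diastereomer mixture | COC1=CC(=O)c2c(C3=C(C)C(=O)C4C(C3=O)C3(O[Si](C)(C)C)C=CC4(O[Si](C)(C)C)O3)c(C)cc(OCOC)c2C1=O | intermediate
19 | 2-(unit A)-3-methyl-4a,8a-dihydronaphthalene-1,4,5,8-tetraone, MOM ether | COC1=CC(=O)c2c(C3=C(C)C(=O)C4C(C3=O)C(=O)C=CC4=O)c(C)cc(OCOC)c2C1=O | intermediate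
20 | 5-O-methoxymethyl ether of the target | COC1=CC(=O)c2c(C3=C(C)C(=O)c4c(O)ccc(O)c4C3=O)c(C)cc(OCOC)c2C1=O | intermediate
21 | 8'-hydroxy-3-methoxyisodiospyrin | COC1=CC(=O)c2c(C3=C(C)C(=O)c4c(O)ccc(O)c4C3=O)c(C)cc(O)c2C1=O | target

Total step count: 8. Longest linear sequence: 6 steps (steps 1, 2, 3, 5, 6, 8).

Steps most likely to fail

1. Step 8. Electron transfer from the very electron-rich furan to the quinone (reduction of the quinone with loss of the diene), or a conjugate addition that stops after the first C–C bond, may outrun ring closure. The fallback sets out from 15 and comes back at 21; it builds the same ring with a carbocyclic diene and extrudes ethene. 1,4-Bis(trimethylsilyloxy)cyclohexa-1,3-diene F1 (from cyclohexane-1,4-dione, Me3SiCl, Et3N, DMF) should add to the CH=CH bond of 15 (toluene, 60–80 °C) to give the bicyclo[2.2.2]octene cycloadduct F2. Enolisation with Et3N should give the bridged hydroquinone F3, and Ag2O should oxidise it to the bridged quinone F4. Heating (xylene, 140 °C) should expel ethene in an Alder–Rickert retro-Diels–Alder cleavage to the bis(trimethylsilyl) ether F5 of 20, and HCl in MeOH then removes the silyl and MOM groups to give 21.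

2. Step 6. The 6π closure has to take place at the ring carbon next to the twisted biaryl axis; if it is slowed, the dienylketene may be drained by lactonisation with the neighbouring hydroxyl or by dimerisation. Partial loss of the MOM acetal under the acidic cerium oxidation is the lesser concern. The fallback sets out from 9 (and uses 3) and comes back at 14; it annulates first and couples afterwards. Commercial 4-bromo-3-methylphenol is iodinated ortho to the hydroxyl (I2, morpholine, CH2Cl2) to 4-bromo-2-iodo-5-methylphenol F6 and protected (MOMCl, iPr2NEt) as 1-bromo-5-iodo-4-(methoxymethoxy)-2-methylbenzene F7. Iodine–lithium exchange (n-BuLi, THF, −78 °C) gives [5-bromo-2-(methoxymethoxy)-4-methylphenyl]lithium F8, which adds to 9 to give the cyclobutenone F9. Thermolysis (toluene, 110 °C) passes through the dienylketene F10, which now closes next to bromine only, to the bromonaphthalene-1,4-diol F11, and Ag2O gives 8-bromo-3-methoxy-5-(methoxymethoxy)-7-methylnaphthalene-1,4-dione F12. Bromide 3 is converted by bromine–lithium exchange (n-BuLi, THF, −78 °C) into (3,6-dimethoxy-2-methylphenyl)lithium F13 and then (B(OMe)3; dilute acid) into (3,6-dimethoxy-2-methylphenyl)boronic acid F14. Suzuki–Miyaura coupling of F12 with F14 (Pd(OAc)2, SPhos, K3PO4, toluene, 100 °C) should give 14, which (NH4)2Ce(NO3)6 oxidises to 15 as in step 6.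

3. Step 5. Metalation between the MOM ether and the methyl group, or next to a methoxy group of the other ring, would lead to isomeric adducts. The fallback sets out from 5 and comes back at 10; it fixes the position of the metal with a halogen. Phenol 5 is iodinated at its less hindered ortho position (I2, morpholine, CH2Cl2; the phenol reacts far faster than the dimethoxyarene) to 5-iodo-3',6'-dimethoxy-2,2'-dimethylbiphenyl-4-ol F15. Protection (MOMCl, iPr2NEt) gives 5'-iodo-3,6-dimethoxy-4'-(methoxymethoxy)-2,2'-dimethylbiphenyl F16, and iodine–lithium exchange (n-BuLi, THF, −78 °C) gives aryllithium 10, which is added to 9 as in step 5.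

Further compounds
F1 | step 8 | 1,4-bis(trimethylsilyloxy)cyclohexa-1,3-diene | C[Si](C)(C)OC1=CC=C(O[Si](C)(C)C)CC1
F2 | step 8 | bicyclo[2.2.2]octene cycloadduct of 15 and F1 (cis-fused, diastereomer mixture) | COC1=CC(=O)c2c(C3=C(C)C(=O)C4C(C3=O)C3(O[Si](C)(C)C)CCC4(O[Si](C)(C)C)C=C3)c(C)cc(OCOC)c2C1=O
F3 | step 8 | bridged hydroquinone (enol form of F2) | COC1=CC(=O)c2c(-c3c(C)c(O)c4c(c3O)C3(O[Si](C)(C)C)CCC4(O[Si](C)(C)C)C=C3)c(C)cc(OCOC)c2C1=O
F4 | step 8 | bridged quinone | COC1=CC(=O)c2c(C3=C(C)C(=O)C4=C(C3=O)C3(O[Si](C)(C)C)CCC4(O[Si](C)(C)C)C=C3)c(C)cc(OCOC)c2C1=O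
F5 | step 8 | 5',8'-bis(trimethylsilyl) ether of 20 | COC1=CC(=O)c2c(C3=C(C)C(=O)c4c(O[Si](C)(C)C)ccc(O[Si](C)(C)C)c4C3=O)c(C)cc(OCOC)c2C1=O
F6 | step 6 | 4-bromo-2-iodo-5-methylphenol | Cc1cc(O)c(I)cc1Br
F7 | step 6 | 1-bromo-5-iodo-4-(methoxymethoxy)-2-methylbenzene | Cc1cc(OCOC)c(I)cc1Br
F8 | step 6 | [5-bromo-2-(methoxymethoxy)-4-methylphenyl]lithium | [Li]c1cc(Br)c(C)cc1OCOC
F9 | step 6 | 4-[5-bromo-2-(methoxymethoxy)-4-methylphenyl]-4-hydroxy-3-methoxycyclobut-2-en-1-one (racemic) | COC1=CC(=O)C1(O)c1cc(Br)c(C)cc1OCOC
F10 | step 6 | dienylketene from ring opening of F9 | COC(C=C=O)=C(O)c1cc(Br)c(C)cc1OCOC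
F11 | step 6 | 8-bromo-3-methoxy-5-(methoxymethoxy)-7-methylnaphthalene-1,4-diol | COc1cc(O)c2c(Br)c(C)cc(OCOC)c2c1O
F12 | step 6 | 8-bromo-3-methoxy-5-(methoxymethoxy)-7-methylnaphthalene-1,4-dione | COC1=CC(=O)c2c(Br)c(C)cc(OCOC)c2C1=O
F13 | step 6 | (3,6-dimethoxy-2-methylphenyl)lithium | [Li]c1c(C)c(OC)ccc1OC
F14 | step 6 | (3,6-dimethoxy-2-methylphenyl)boronic acid | COc1ccc(OC)c(B(O)O)c1C
F15 | step 5 | 5-iodo-3',6'-dimethoxy-2,2'-dimethylbiphenyl-4-ol | Cc1cc(O)c(I)cc1-c1c(C)c(OC)ccc1OC
F16 | step 5 | 5'-iodo-3,6-dimethoxy-4'-(methoxymethoxy)-2,2'-dimethylbiphenyl | Cc1cc(OCOC)c(I)cc1-c1c(C)c(OC)ccc1OC
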